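**Plan**

1. Retrosynthetic cuts: N1–H is masked as an N-Boc carbamate. The C1'–C2' bond of the tricosyl chain is traced back to a C1'=C2' alkene, and this alkene is split by a Wittig disconnection into a (pyrrol-3-ylmethyl)phosphonium salt (ring plus C1') and docosanal (C2'–C23').
2. Forward, ring part: the pyrrole ring is bought intact as methyl 3-methyl-1H-pyrrole-2-carboxylate. N-Boc protection, bromination of the C3 methyl group and quaternisation with PPh3 arm C1'. Docosanal comes from docosan-1-ol.
3. Forward, union: the chain is joined in a single olefination (no ring is formed anywhere in the route), then the alkene is hydrogenated and the Boc group removed.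
4. Enabling feature: C1' sits on ring C3 and is conjugated through the C3=C2 bond of the pyrrole with the C2 ester carbonyl. It therefore supports a benzylic-type radical (bromination) and a semi-stabilised ylide (olefination), and the other 22 carbons are a plain aldehyde.
5. Stereochemistry: the target has no stereocentre. The only stereo-element created, the C1'=C2' geometry, is erased by hydrogenation.

Key step: step 5

Remark: side-chain carbons are counted C1' (on the ring) to C23'. The olefination is expected to give both alkene isomers, which are carried on together; the E isomer is the one drawn.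

**Route**

Step 1
Reactants: 1 methyl 3-methyl-1H-pyrrole-2-carboxylate
Product: 2 1-tert-butyl 2-methyl 3-methyl-1H-pyrrole-1,2-dicarboxylate
Conditions: Boc2O (1.2 equiv), DMAP (0.1 equiv), MeCN, rt
Reagents that add atoms: di-tert-butyl dicarbonate, CC(C)(C)OC(=O)OC(=O)OC(C)(C)C
Why: DMAP-catalysed N-acylation with Boc2O (carbamate protection) is reliable for pyrrole-2-carboxylates because the ester acidifies the N–H, and the carbamate both deactivates the ring toward electrophilic bromine in step 2 and ties up the nitrogen lone pair that would otherwise ionise a pyrrol-3-ylmethyl halide or phosphonium salt.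

Step 2
Reactants: 2 1-tert-butyl 2-methyl 3-methyl-1H-pyrrole-1,2-dicarboxylate
Product: 3 1-tert-butyl 2-methyl 3-(bromomethyl)-1H-pyrrole-1,2-dicarboxylate
Conditions: NBS (1.05 equiv), AIBN (5 mol%), PhCF3 (or CCl4), 80 °C
Reagents that add atoms: N-bromosuccinimide, O=C1CCC(=O)N1Br
Why: Wohl–Ziegler radical bromination should take the side chain, because the C3 methyl hydrogens are benzylic-type and give a radical delocalised into the ring and the C2 ester, while the N-carbamate and C2 ester together suppress ionic bromination at C4 and C5 in a non-polar solvent.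

Step 3
Reactants: 3 1-tert-butyl 2-methyl 3-(bromomethyl)-1H-pyrrole-1,2-dicarboxylate; 4 triphenylphosphine
Product: 5 {[1-(tert-butoxycarbonyl)-2-(methoxycarbonyl)-1H-pyrrol-3-yl]methyl}triphenylphosphonium bromide
Conditions: PPh3 (1.1 equiv), toluene, 60 °C; salt filtered off
Reagents that add atoms: none
Why: SN2 quaternisation of triphenylphosphine by a primary, benzylic-type bromide is fast at moderate temperature, and the salt should crystallise from toluene, which drives the reaction and keeps the N-Boc group well below its thermal cleavage range.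

Step 4
Reactants: 6 docosan-1-ol
Product: 7 docosanal
Conditions: TEMPO (10 mol%), PhI(OAc)2 (1.1 equiv), CH2Cl2, 30 °C
Reagents that add atoms: none
Why: Oxoammonium (TEMPO-catalysed) oxidation with PhI(OAc)2 as terminal oxidant converts unhindered primary alcohols into aldehydes without over-oxidation under anhydrous conditions, and gentle warming keeps the waxy alcohol in solution.

Step 5
Reactants: 5 {[1-(tert-butoxycarbonyl)-2-(methoxycarbonyl)-1H-pyrrol-3-yl]methyl}triphenylphosphonium bromide; 7 docosanal
Product: 10 1-tert-butyl 2-methyl 3-(tricos-1-en-1-yl)-1H-pyrrole-1,2-dicarboxylate (E/Z mixture), via phosphonium ylide 8 (not isolated), via oxaphosphetane 9 (not isolated)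
Conditions: K2CO3 (3 equiv), 18-crown-6 (10 mol%), 7 (1.1 equiv), CH2Cl2, reflux
Reagents that add atoms: none
Why: Under solid–liquid phase-transfer conditions the carbonate removes a proton from the P–CH2 group of 5, which is acidified by phosphorus and by conjugation through C3=C2 with the ester carbonyl, to give the semi-stabilised ylide 8. The ylide adds to the unhindered aldehyde 7 by [2+2] cycloaddition to oxaphosphetane 9, and cycloreversion releases Ph3PO and alkene 10, creating the C1'=C2' bond and attaching all 22 remaining chain carbons at once. The closest known reaction type is the Wittig olefination of benzyl-type (heteroarylmethyl) ylides with aliphatic aldehydes using K2CO3 and a crown ether, which is well established. No ring of the product is closed (the four-membered ring of 9 is transient) and no stereocentre is created; the two stereocentres of 9 are uncontrolled and vanish on fragmentation, and the E/Z outcome is immaterial because both isomers converge in step 6. The selectivity required is deprotonation without attack on the carbamate or the ester, which the weakly basic, non-nucleophilic carbonate should secure, while the N-Boc group prevents the nitrogen lone pair from expelling phosphine toward an azafulvene.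

Step 6
Reactants: 10 1-tert-butyl 2-methyl 3-(tricos-1-en-1-yl)-1H-pyrrole-1,2-dicarboxylate
Product: 11 1-tert-butyl 2-methyl 3-tricosyl-1H-pyrrole-1,2-dicarboxylate
Conditions: H2 (1 atm), 10% Pd/C, EtOAc/THF, rt
Reagents that add atoms: none
Why: Heterogeneous catalytic hydrogenation saturates the conjugated 1,2-disubstituted alkene rapidly at atmospheric pressure, under which the doubly acyl-substituted pyrrole ring, the methyl ester and the carbamate are expected to stay untouched, and both alkene isomers give the same tricosyl chain.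

Step 7
Reactants: 11 1-tert-butyl 2-methyl 3-tricosyl-1H-pyrrole-1,2-dicarboxylate
Product: 13 methyl 3-tricosyl-1H-pyrrole-2-carboxylate, via N-carboxylic acid 12 (not isolated)
Conditions: CF3CO2H, CH2Cl2, 0 °C to rt
Reagents that add atoms: none
Why: Acidolytic Boc cleavage proceeds by protonation of the carbamate and loss of 2-methylpropene to N-carboxylic acid 12, which decarboxylates spontaneously to the N–H pyrrole, and the ester-deactivated ring is not expected to be tert-butylated or degraded by CF3CO2H.

**Compound list**

1 | methyl 3-methyl-1H-pyrrole-2-carboxylate | Cc1cc[nH]c1C(=O)OC | starting material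
2 | 1-tert-butyl 2-methyl 3-methyl-1H-pyrrole-1,2-dicarboxylate | Cc1ccn(C(=O)OC(C)(C)C)c1C(=O)OC | intermediate
3 | 1-tert-butyl 2-methyl 3-(bromomethyl)-1H-pyrrole-1,2-dicarboxylate | BrCc1ccn(C(=O)OC(C)(C)C)c1C(=O)OC | intermediate
4 | triphenylphosphine | c1ccc(P(c2ccccc2)c2ccccc2)cc1 | starting material
5 | {[1-(tert-butoxycarbonyl)-2-(methoxycarbonyl)-1H-pyrrol-3-yl]methyl}triphenylphosphonium bromide | COC(=O)c1c(C[P+](c2ccccc2)(c2ccccc2)c2ccccc2)ccn1C(=O)OC(C)(C)C.[Br-] | intermediate
6 | docosan-1-ol | CCCCCCCCCCCCCCCCCCCCCCO | starting material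
7 | docosanal | CCCCCCCCCCCCCCCCCCCCCC=O | intermediate
8 | 1-tert-butyl 2-methyl 3-[(triphenyl-λ5-phosphanylidene)methyl]-1H-pyrrole-1,2-dicarboxylate (ylide; formed in the flask) | COC(=O)c1c(C=P(c2ccccc2)(c2ccccc2)c2ccccc2)ccn1C(=O)OC(C)(C)C | intermediate
9 | 1-tert-butyl 2-methyl 3-(4-henicosyl-2,2,2-triphenyl-1,2λ5-oxaphosphetan-3-yl)-1H-pyrrole-1,2-dicarboxylate (cis/trans mixture, racemic; formed in the flask) | CCCCCCCCCCCCCCCCCCCCCC1OP(c2ccccc2)(c2ccccc2)(c2ccccc2)C1c1ccn(C(=O)OC(C)(C)C)c1C(=O)OC | intermediate
10 | 1-tert-butyl 2-methyl 3-(tricos-1-en-1-yl)-1H-pyrrole-1,2-dicarboxylate (E/Z mixture; E isomer drawn) | CCCCCCCCCCCCCCCCCCCCC/C=C/c1ccn(C(=O)OC(C)(C)C)c1C(=O)OC | intermediate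
11 | 1-tert-butyl 2-methyl 3-tricosyl-1H-pyrrole-1,2-dicarboxylate | CCCCCCCCCCCCCCCCCCCCCCCc1ccn(C(=O)OC(C)(C)C)c1C(=O)OC | intermediate
12 | 2-(methoxycarbonyl)-3-tricosyl-1H-pyrrole-1-carboxylic acid (formed in the flask) | CCCCCCCCCCCCCCCCCCCCCCCc1ccn(C(=O)O)c1C(=O)OC | intermediate
13 | methyl 3-tricosyl-1H-pyrrole-2-carboxylate | CCCCCCCCCCCCCCCCCCCCCCCc1cc[nH]c1C(=O)OC | target

**Step count**

Total steps: 7. Longest linear sequence: 6 (steps 1, 2, 3, 5, 6, 7); the aldehyde branch is step 4.

**Steps most likely to fail**

1. Step 2. Ionic bromination of the ring at C4 or C5 may compete with hydrogen abstraction from the methyl group, and the bromomethyl group may be brominated a second time.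
Fallback (sets out from 1, returns at 13): the nitrogen is sulfonylated instead (NaH, PhSO2Cl, THF) to give methyl 1-(benzenesulfonyl)-3-methyl-1H-pyrrole-2-carboxylate F1, whose ring is much less electron-rich than that of 2 and whose protecting group has no brominable C–H. Wohl–Ziegler bromination (NBS, AIBN) should then give methyl 1-(benzenesulfonyl)-3-(bromomethyl)-1H-pyrrole-2-carboxylate F2, and triphenylphosphine 4 converts it into {[1-(benzenesulfonyl)-2-(methoxycarbonyl)-1H-pyrrol-3-yl]methyl}triphenylphosphonium bromide F3. Treatment with K2CO3/18-crown-6 and docosanal 7 passes through the N-benzenesulfonyl ylide F4 and the N-benzenesulfonyl oxaphosphetane F5 to methyl 1-(benzenesulfonyl)-3-(tricos-1-en-1-yl)-1H-pyrrole-2-carboxylate F6. Hydrogenation over Pd/C gives methyl 1-(benzenesulfonyl)-3-tricosyl-1H-pyrrole-2-carboxylate F7, and Bu4NF in THF at reflux removes the sulfonyl group to give 13.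

2. Step 5. Base-mediated loss of the carbamate from the salt or the ylide may be followed by expulsion of triphenylphosphine and oligomerisation through an azafulvene, or the delocalised ylide may add so slowly that the enolisable aldehyde self-condenses.
Fallback (sets out from 3 and 6, uses 4, returns at 11): the polarity of the olefination is reversed so that no carbanion is generated next to the pyrrole. Kornblum-type oxidation of bromide 3 with N-methylmorpholine N-oxide in MeCN gives 1-tert-butyl 2-methyl 3-formyl-1H-pyrrole-1,2-dicarboxylate F8. Docosan-1-ol 6 is converted by an Appel reaction (CBr4, PPh3) into 1-bromodocosane F9, which is heated with triphenylphosphine 4 to give docosyltriphenylphosphonium bromide F10. Deprotonation with NaN(SiMe3)2 in THF at −78 °C gives docosylidenetriphenylphosphorane F11, which adds to F8 through the reversed-polarity oxaphosphetane F12 to give the Z-rich alkene 1-tert-butyl 2-methyl 3-[(Z)-tricos-1-en-1-yl]-1H-pyrrole-1,2-dicarboxylate F13. Hydrogenation as in step 6 gives 11.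

3. Step 6. Partial saturation of the N-acylated pyrrole ring may compete with reduction of the alkene, or the catalyst may stall through poisoning by phosphorus residues carried over from the olefination.
Fallback (sets out from 10, returns at 13): the endgame order is inverted and the metal catalyst avoided. Methanolysis of the carbamate (K2CO3, MeOH/THF, rt) gives methyl 3-(tricos-1-en-1-yl)-1H-pyrrole-2-carboxylate F14, and the side-chain alkene is then reduced with diimide generated from TsNHNH2 and NaOAc in refluxing DME/water, a reagent that cannot touch the aromatic ring, to give 13 directly.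

**Further compounds**

F1 | step 2 | methyl 1-(benzenesulfonyl)-3-methyl-1H-pyrrole-2-carboxylate | Cc1ccn(S(=O)(=O)c2ccccc2)c1C(=O)OC
F2 | step 2 | methyl 1-(benzenesulfonyl)-3-(bromomethyl)-1H-pyrrole-2-carboxylate | BrCc1ccn(S(=O)(=O)c2ccccc2)c1C(=O)OC
F3 | step 2 | {[1-(benzenesulfonyl)-2-(methoxycarbonyl)-1H-pyrrol-3-yl]methyl}triphenylphosphonium bromide | COC(=O)c1c(C[P+](c2ccccc2)(c2ccccc2)c2ccccc2)ccn1S(=O)(=O)c1ccccc1.[Br-]
F4 | step 2 | methyl 1-(benzenesulfonyl)-3-[(triphenyl-λ5-phosphanylidene)methyl]-1H-pyrrole-2-carboxylate (N-benzenesulfonyl ylide) | COC(=O)c1c(C=P(c2ccccc2)(c2ccccc2)c2ccccc2)ccn1S(=O)(=O)c1ccccc1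
F5 | step 2 | methyl 1-(benzenesulfonyl)-3-(4-henicosyl-2,2,2-triphenyl-1,2λ5-oxaphosphetan-3-yl)-1H-pyrrole-2-carboxylate (N-benzenesulfonyl oxaphosphetane; cis/trans mixture, racemic) | CCCCCCCCCCCCCCCCCCCCCC1OP(c2ccccc2)(c2ccccc2)(c2ccccc2)C1c1ccn(S(=O)(=O)c2ccccc2)c1C(=O)OC
F6 | step 2 | methyl 1-(benzenesulfonyl)-3-(tricos-1-en-1-yl)-1H-pyrrole-2-carboxylate (E/Z mixture; E isomer drawn) | CCCCCCCCCCCCCCCCCCCCC/C=C/c1ccn(S(=O)(=O)c2ccccc2)c1C(=O)OC
F7 | step 2 | methyl 1-(benzenesulfonyl)-3-tricosyl-1H-pyrrole-2-carboxylate | CCCCCCCCCCCCCCCCCCCCCCCc1ccn(S(=O)(=O)c2ccccc2)c1C(=O)OC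
F8 | step 5 | 1-tert-butyl 2-methyl 3-formyl-1H-pyrrole-1,2-dicarboxylate | O=Cc1ccn(C(=O)OC(C)(C)C)c1C(=O)OC
F9 | step 5 | 1-bromodocosane | CCCCCCCCCCCCCCCCCCCCCCBr
F10 | step 5 | docosyltriphenylphosphonium bromide | CCCCCCCCCCCCCCCCCCCCCC[P+](c1ccccc1)(c1ccccc1)c1ccccc1.[Br-]
F11 | step 5 | docosylidenetriphenylphosphorane | CCCCCCCCCCCCCCCCCCCCCC=P(c1ccccc1)(c1ccccc1)c1ccccc1
F12 | step 5 | 1-tert-butyl 2-methyl 3-(3-henicosyl-2,2,2-triphenyl-1,2λ5-oxaphosphetan-4-yl)-1H-pyrrole-1,2-dicarboxylate (reversed-polarity oxaphosphetane; cis expected to dominate, racemic, configuration not encoded) | CCCCCCCCCCCCCCCCCCCCCC1C(c2ccn(C(=O)OC(C)(C)C)c2C(=O)OC)OP1(c1ccccc1)(c1ccccc1)c1ccccc1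
F13 | step 5 | 1-tert-butyl 2-methyl 3-[(Z)-tricos-1-en-1-yl]-1H-pyrrole-1,2-dicarboxylate | C(/CCCCCCCCCCCCCCCCCCCCC)=C/c1ccn(C(=O)OC(C)(C)C)c1C(=O)OC
F14 | step 6 | methyl 3-(tricos-1-en-1-yl)-1H-pyrrole-2-carboxylate (E/Z mixture; E isomer drawn) | CCCCCCCCCCCCCCCCCCCCC/C=C/c1cc[nH]c1C(=O)OC
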